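**Plan**

- Retrosynthetic cuts: C1=C10 (ring-closing metathesis), then C2–C3 and C8–C9 plus the C8 ester (allyl and 2-methylallyl additions to aldehydes, tigloylation), then the lactone O–C6 bond (key step), then C7–C11 (Ireland–Claisen).
- Forward order: the Ireland–Claisen rearrangement joins C11 to C7 and leaves a C5=C6 olefin; this is turned into a 2-alkenyl-2-methyloxirane (C3–C4 oxirane). The γ-lactone ring closes first by O–C6 bond formation, then come the C8 arm, the C4–C5 oxirane ring and the C3 arm, and the ten-membered ring closes last.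
- Enabling feature: in the array O3–C3–C4(Me)(O)–C5–C6–O(lactone), C6 is allylic to the C4=C5 unit hidden in the final oxirane and 1,4 to O3. A C3–C4 oxirane next to a C5=C6 olefin is therefore a latent C4–C5–C6 π-allyl, which the C12 carboxylate traps at C6 (ring O–C6–C7–C11–C12), freeing O3 and the (E)-C4=C5 olefin in the same event.
- Stereochemistry: C7 and C11 by chirality transfer from a CBS-derived (S)-carbinol; C6 from C7 (trans-lactone under equilibrating conditions); C4/C5 by Sharpless epoxidation; C3 and C8 by reagent-controlled Brown allylborations; the (Z)-olefin by the ring.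

Key step: step 7

Remark: atoms are named by germacrane locants (lactone carbonyl C12 bonded to the oxygen on C6, ester on C8, hydroxyl on C3); compound 15 is carried as both epimers at its oxirane carbon, which becomes sp2 in step 7.

**Route**

Step 1
Reactants: 1 2,2-dimethoxyacetaldehyde (commercial aqueous solution); 2 1-(triphenyl-λ5-phosphanylidene)propan-2-one
Product: 3 (3E)-5,5-dimethoxypent-3-en-2-one
Conditions: CH2Cl2, 23 → 40 °C
Reagents that add atoms: none
Why: Wittig olefination with a ketone-stabilised ylide should give the (E)-enone and tolerates the aqueous aldehyde; no stereocentre is formed.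

Step 2
Reactants: 3
Product: 5 (2S,3E)-5,5-dimethoxypent-3-en-2-ol, via borate ester 4 (not isolated)
Conditions: (R)-2-methyl-CBS-oxazaborolidine (15 mol %), catecholborane, toluene, −78 °C; MeOH, then aq. NaOH wash
Reagents that add atoms: none
Why: Corey–Bakshi–Shibata reduction, in which the (R)-oxazaborolidine binds the ketone with the alkenyl group as the large substituent and delivers hydride to one carbonyl face, should set the (S)-carbinol that later relays its chirality.

Step 3
Reactants: 5; 6 propanoyl chloride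
Product: 7 (2S,3E)-5,5-dimethoxypent-3-en-2-yl propanoate
Conditions: pyridine, DMAP (cat.), CH2Cl2, 0 °C
Reagents that add atoms: none
Why: O-acylation (nucleophilic acyl substitution) of the secondary allylic alcohol, which leaves the stereocentre untouched.

Step 4
Reactants: 7
Product: 11 methyl (2R,3R,4E)-3-(dimethoxymethyl)-2-methylhex-4-enoate, via silyl ketene acetal 8 (not isolated), via trimethylsilyl ester 9 (not isolated), via carboxylic acid 10 (not isolated)
Conditions: LiN(iPr)2, Me3SiCl/Et3N, THF, −78 → 23 °C, then 60 °C; aq. NaOH, then citric acid to pH 4; Me3SiCHN2, MeOH/toluene, 0 °C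
Reagents that add atoms: trimethylsilyldiazomethane, C[Si](C)(C)C=[N+]=[N-]
Why: Ireland–Claisen rearrangement, in which kinetic enolisation in THF puts the enolate methyl cis to the allyloxy oxygen and the silyl ketene acetal rearranges through a chair with the carbinol methyl equatorial, should relay the (S)-centre and the (E)-olefin into the 2,3-anti (2R,3R) pair and a new (E)-olefin, the crude acid being methylated at once.

Step 5
Reactants: 11; 2
Product: 14 methyl (2R,3R,4E)-3-(dimethoxymethyl)-2-methyl-6-oxohept-4-enoate, via ozonide 12 (not isolated), via aldehyde 13 (not isolated)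
Conditions: O3, CH2Cl2, −78 °C; PPh3, −78 → 23 °C; then 2, 23 °C
Reagents that add atoms: none
Why: ozonolysis with reductive work-up followed in the same flask by Wittig olefination with the stabilised ylide should exchange the propenyl end for the (E)-enone under neutral conditions that do not epimerise the α-centre of the transient aldehyde.

Step 6
Reactants: 14
Product: 15 methyl (2R,3R,4E)-3-(dimethoxymethyl)-2-methyl-5-(2-methyloxiran-2-yl)pent-4-enoate (both oxirane epimers)
Conditions: Me3S+ I−, KN(SiMe3)2, THF, −10 °C; then 14, −10 → 0 °C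
Reagents that add atoms: trimethylsulfonium iodide, C[S+](C)C.[I-]
Why: Corey–Chaykovsky epoxidation, in which dimethylsulfonium methylide adds 1,2 to the enone carbonyl and closes the oxirane, forms the new quaternary centre without control, which is harmless because step 7 erases it.

Step 7
Reactants: 15
Product: 17 (3R,4S,5R)-4-(dimethoxymethyl)-5-[(1E)-3-hydroxy-2-methylprop-1-en-1-yl]-3-methyloxolan-2-one, via lithium carboxylate 16 (not isolated)
Conditions: LiOH, THF/H2O (3:1), 0 → 23 °C; then AcOH to pH 6–7, Pd(PPh3)4 (5 mol %), 23 °C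
Reagents that add atoms: lithium hydroxide, [Li+].[OH-]
Why: After saponification, zerovalent palladium ionises the allylic C4–O bond of the 2-alkenyl-2-methyloxirane with release of ring strain and gives a C4–C5–C6 π-allylpalladium alkoxide, whose C6 terminus is attacked by the carboxylate oxygen on the face opposite to the metal while the alkoxide is protonated to the C3 alcohol. The closest known reaction type is the palladium-catalysed 1,4-addition of carboxylic acids to 1,3-diene monoepoxides (Tsuji–Trost reaction of vinyl oxiranes), here run within one molecule. The lactone ring (O–C6–C7–C11–C12) closes in the 5-exo mode on the allyl terminus, whereas attack at C4 would need a seven-membered ring. The new stereocentre C6 is controlled by C7: the allylic lactone can ionise again and the two π-allyl faces interconvert, so both oxirane epimers should converge on the lactone with the C6 alkenyl group trans to the C7 dimethoxymethyl group, the all-cis alternative being strongly disfavoured. The step needs C6 over C4 attack, the (E)-geometry of the new C4=C5 bond and capture faster than β-hydride loss; the tether secures the first, the preference of the small methyl group for the anti position of the π-allyl the second, and the intramolecular nucleophile the third.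

Step 8
Reactants: 17
Product: 18 (3R,4S,5R)-5-[(1E)-3-{[tert-butyl(diphenyl)silyl]oxy}-2-methylprop-1-en-1-yl]-4-(dimethoxymethyl)-3-methyloxolan-2-one
Conditions: t-BuPh2SiCl, imidazole, DMF, 0 → 23 °C
Reagents that add atoms: tert-butyl(chloro)diphenylsilane, CC(C)(C)[Si](Cl)(c1ccccc1)c1ccccc1
Why: silylation of the primary allylic alcohol masks O3 while the C8 arm is built; no stereocentre is touched.

Step 9
Reactants: 18
Product: 19 (2R,3S,4R)-2-[(1E)-3-{[tert-butyl(diphenyl)silyl]oxy}-2-methylprop-1-en-1-yl]-4-methyl-5-oxooxolane-3-carbaldehyde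
Conditions: 10% aq. oxalic acid on SiO2, CH2Cl2, 23 °C; used at once
Reagents that add atoms: water, O
Why: mild acid hydrolysis of the dimethyl acetal on wet silica should free the C8 aldehyde without loss of the silyl ether, and the non-basic medium should avoid enolisation at C7 and β-elimination of the lactone oxygen.

Step 10
Reactants: 19
Product: 21 (3R,4R,5R)-5-[(1E)-3-{[tert-butyl(diphenyl)silyl]oxy}-2-methylprop-1-en-1-yl]-4-[(1R)-1-hydroxy-3-methylbut-3-en-1-yl]-3-methyloxolan-2-one, via borinate 20 (not isolated)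
Conditions: (+)-B-methoxydiisopinocampheylborane (from (−)-α-pinene), 2-methylallylmagnesium chloride, Et2O, −78 → 23 °C; then 19, −78 °C; pH 7 buffer, H2O2, 0 °C
Reagents that add atoms: 2-methylallylmagnesium chloride, CC(=C)C[Mg]Cl
Why: Brown allylboration, in which the 2-methylallyl group is delivered through a chair Zimmerman–Traxler transition state under reagent control to the Re face of the aldehyde, should set (8R), and the oxygen stays on boron until the neutral oxidative work-up so that the lactone should not migrate.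

Step 11
Reactants: 21; 22 (2E)-2-methylbut-2-enoic acid (tiglic acid)
Product: 23 (1R)-1-[(2R,3R,4R)-2-[(1E)-3-{[tert-butyl(diphenyl)silyl]oxy}-2-methylprop-1-en-1-yl]-4-methyl-5-oxooxolan-3-yl]-3-methylbut-3-en-1-yl (2E)-2-methylbut-2-enoate
Conditions: 2,4,6-trichlorobenzoyl chloride, Et3N, THF, 23 °C; then 21, DMAP, toluene, 23 → 40 °C
Reagents that add atoms: none
Why: Yamaguchi esterification through the mixed anhydride should acylate the hindered secondary alcohol with retention at C8 and avoids the deconjugation that an enoyl chloride with amine base can suffer.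

Step 12
Reactants: 23
Product: 24 (1R)-1-[(2R,3R,4R)-2-[(1E)-3-hydroxy-2-methylprop-1-en-1-yl]-4-methyl-5-oxooxolan-3-yl]-3-methylbut-3-en-1-yl (2E)-2-methylbut-2-enoate
Conditions: HF·pyridine, pyridine, THF, 0 → 23 °C
Reagents that add atoms: none
Why: fluoride-mediated desilylation under buffered conditions, which the tiglate and the lactone should survive, frees the primary allylic alcohol.

Step 13
Reactants: 24
Product: 25 (1R)-1-[(2S,3R,4R)-2-[(2R,3R)-3-(hydroxymethyl)-3-methyloxiran-2-yl]-4-methyl-5-oxooxolan-3-yl]-3-methylbut-3-en-1-yl (2E)-2-methylbut-2-enoate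
Conditions: Ti(OiPr)4 (20 mol %), (−)-diisopropyl D-tartrate, t-BuOOH, 4 Å molecular sieves, CH2Cl2, −20 °C
Reagents that add atoms: tert-butyl hydroperoxide, CC(C)(C)OO
Why: Sharpless asymmetric epoxidation, in which the titanium tartrate complex delivers oxygen to one face of the primary allylic alcohol under reagent control, should give the (4R,5R)-oxirane and leaves the electron-poor tiglate and the isolated 1,1-disubstituted olefin alone.

Step 14
Reactants: 25
Product: 26 (1R)-1-[(2S,3R,4R)-2-[(2R,3S)-3-formyl-3-methyloxiran-2-yl]-4-methyl-5-oxooxolan-3-yl]-3-methylbut-3-en-1-yl (2E)-2-methylbut-2-enoate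
Conditions: Dess–Martin periodinane, pyridine, CH2Cl2, 0 → 23 °C
Reagents that add atoms: none
Why: Dess–Martin oxidation of the primary epoxy alcohol under buffered conditions gives the non-enolisable α,α-disubstituted epoxy aldehyde without change at any stereocentre.

Step 15
Reactants: 26
Product: 28 (1R)-1-[(2S,3R,4R)-2-[(2R,3R)-3-[(1S)-1-hydroxybut-3-en-1-yl]-3-methyloxiran-2-yl]-4-methyl-5-oxooxolan-3-yl]-3-methylbut-3-en-1-yl (2E)-2-methylbut-2-enoate, via borinate 27 (not isolated)
Conditions: (−)-B-methoxydiisopinocampheylborane (from (+)-α-pinene), allylmagnesium bromide, Et2O, −78 → 23 °C; then 26, −78 °C; pH 7 buffer, H2O2, 0 °C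
Reagents that add atoms: allylmagnesium bromide, C=CC[Mg]Br
Why: Brown allylboration under reagent control, with allyl transfer to the Si face of the aldehyde through the chair transition state, should set (3S), the hydroxyl/oxirane relationship that hydroxyl-directed epoxidation of an acyclic secondary allylic alcohol with a geminal methyl group would not give.

Step 16
Reactants: 28
Product: 29 (3S,4R,5R,6S,7R,8R,11R)-4,5-epoxy-3-hydroxy-8-[(2E)-2-methylbut-2-enoyloxy]germacr-1(10)Z-en-12,6-olide (CNP0265652.4)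
Conditions: second-generation Hoveyda–Grubbs catalyst (15 mol %, in portions), toluene (0.5 mM), 80 °C
Reagents that add atoms: none
Why: ring-closing metathesis of the monosubstituted and the 1,1-disubstituted olefin with loss of ethene should close the ten-membered ring, whose size enforces the (Z)-trisubstituted C1=C10 bond, and the free hydroxyl, the oxirane and the esters are tolerated by the ruthenium carbene.

**Compound list**

1 | 2,2-dimethoxyacetaldehyde | COC(OC)C=O | starting material
2 | 1-(triphenyl-λ5-phosphanylidene)propan-2-one | CC(=O)C=P(c1ccccc1)(c1ccccc1)c1ccccc1 | starting material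
3 | (3E)-5,5-dimethoxypent-3-en-2-one | CC(=O)/C=C/C(OC)OC | intermediate
4 | 2-{[(2S,3E)-5,5-dimethoxypent-3-en-2-yl]oxy}-1,3,2-benzodioxaborole | C[C@H](OB1Oc2ccccc2O1)/C=C/C(OC)OC | intermediate
5 | (2S,3E)-5,5-dimethoxypent-3-en-2-ol | C[C@H](O)/C=C/C(OC)OC | intermediate
6 | propanoyl chloride | CCC(Cl)=O | starting material
7 | (2S,3E)-5,5-dimethoxypent-3-en-2-yl propanoate | CCC(=O)O[C@@H](C)/C=C/C(OC)OC | intermediate
8 | [(1E)-1-{[(2S,3E)-5,5-dimethoxypent-3-en-2-yl]oxy}prop-1-en-1-yl]oxy(trimethyl)silane | C/C=C(/O[Si](C)(C)C)O[C@@H](C)/C=C/C(OC)OC | intermediate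
9 | trimethylsilyl (2R,3R,4E)-3-(dimethoxymethyl)-2-methylhex-4-enoate | C[Si](C)(C)OC(=O)[C@H](C)[C@@H](/C=C/C)C(OC)OC | intermediate
10 | (2R,3R,4E)-3-(dimethoxymethyl)-2-methylhex-4-enoic acid | OC(=O)[C@H](C)[C@@H](/C=C/C)C(OC)OC | intermediate
11 | methyl (2R,3R,4E)-3-(dimethoxymethyl)-2-methylhex-4-enoate | COC(=O)[C@H](C)[C@@H](/C=C/C)C(OC)OC | intermediate
12 | methyl (2R,3R)-3-(dimethoxymethyl)-2-methyl-3-(5-methyl-1,2,4-trioxolan-3-yl)propanoate (ozonide, ring stereoisomers) | COC(=O)[C@H](C)[C@@H](C1OOC(C)O1)C(OC)OC | intermediate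
13 | methyl (2R,3S)-3-(dimethoxymethyl)-2-methyl-4-oxobutanoate | COC(=O)[C@H](C)[C@@H](C=O)C(OC)OC | intermediate
14 | methyl (2R,3R,4E)-3-(dimethoxymethyl)-2-methyl-6-oxohept-4-enoate | COC(=O)[C@H](C)[C@@H](/C=C/C(C)=O)C(OC)OC | intermediate
15 | methyl (2R,3R,4E)-3-(dimethoxymethyl)-2-methyl-5-(2-methyloxiran-2-yl)pent-4-enoate (both oxirane epimers) | COC(=O)[C@H](C)[C@@H](/C=C/C1(C)CO1)C(OC)OC | intermediate
16 | lithium (2R,3R,4E)-3-(dimethoxymethyl)-2-methyl-5-(2-methyloxiran-2-yl)pent-4-enoate | [Li+].[O-]C(=O)[C@H](C)[C@@H](/C=C/C1(C)CO1)C(OC)OC | intermediate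
17 | (3R,4S,5R)-4-(dimethoxymethyl)-5-[(1E)-3-hydroxy-2-methylprop-1-en-1-yl]-3-methyloxolan-2-one | OC/C(C)=C/[C@H]1OC(=O)[C@H](C)[C@@H]1C(OC)OC | intermediate
18 | (3R,4S,5R)-5-[(1E)-3-{[tert-butyl(diphenyl)silyl]oxy}-2-methylprop-1-en-1-yl]-4-(dimethoxymethyl)-3-methyloxolan-2-one | CC(C)(C)[Si](OC/C(C)=C/[C@H]1OC(=O)[C@H](C)[C@@H]1C(OC)OC)(c1ccccc1)c1ccccc1 | intermediate
19 | (2R,3S,4R)-2-[(1E)-3-{[tert-butyl(diphenyl)silyl]oxy}-2-methylprop-1-en-1-yl]-4-methyl-5-oxooxolane-3-carbaldehyde | CC(C)(C)[Si](OC/C(C)=C/[C@H]1OC(=O)[C@H](C)[C@@H]1C=O)(c1ccccc1)c1ccccc1 | intermediate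
20 | diisopinocampheylborinic ester of 21 (isopinocampheyl groups from (−)-α-pinene) | CC(C)(C)[Si](OC/C(C)=C/[C@H]1OC(=O)[C@H](C)[C@@H]1[C@H](OB([C@H]2C[C@H]3C[C@@H]([C@@H]2C)C3(C)C)[C@H]2C[C@H]3C[C@@H]([C@@H]2C)C3(C)C)CC(C)=C)(c1ccccc1)c1ccccc1 | intermediate
21 | (3R,4R,5R)-5-[(1E)-3-{[tert-butyl(diphenyl)silyl]oxy}-2-methylprop-1-en-1-yl]-4-[(1R)-1-hydroxy-3-methylbut-3-en-1-yl]-3-methyloxolan-2-one | CC(C)(C)[Si](OC/C(C)=C/[C@H]1OC(=O)[C@H](C)[C@@H]1[C@H](O)CC(C)=C)(c1ccccc1)c1ccccc1 | intermediate
22 | (2E)-2-methylbut-2-enoic acid (tiglic acid) | C/C=C(\C)C(=O)O | starting material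
23 | (1R)-1-[(2R,3R,4R)-2-[(1E)-3-{[tert-butyl(diphenyl)silyl]oxy}-2-methylprop-1-en-1-yl]-4-methyl-5-oxooxolan-3-yl]-3-methylbut-3-en-1-yl (2E)-2-methylbut-2-enoate | CC(C)(C)[Si](OC/C(C)=C/[C@H]1OC(=O)[C@H](C)[C@@H]1[C@@H](CC(C)=C)OC(=O)/C(C)=C/C)(c1ccccc1)c1ccccc1 | intermediate
24 | (1R)-1-[(2R,3R,4R)-2-[(1E)-3-hydroxy-2-methylprop-1-en-1-yl]-4-methyl-5-oxooxolan-3-yl]-3-methylbut-3-en-1-yl (2E)-2-methylbut-2-enoate | OC/C(C)=C/[C@H]1OC(=O)[C@H](C)[C@@H]1[C@@H](CC(C)=C)OC(=O)/C(C)=C/C | intermediate
25 | (1R)-1-[(2S,3R,4R)-2-[(2R,3R)-3-(hydroxymethyl)-3-methyloxiran-2-yl]-4-methyl-5-oxooxolan-3-yl]-3-methylbut-3-en-1-yl (2E)-2-methylbut-2-enoate | OC[C@@]1(C)O[C@@H]1[C@H]1OC(=O)[C@H](C)[C@@H]1[C@@H](CC(C)=C)OC(=O)/C(C)=C/C | intermediate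
26 | (1R)-1-[(2S,3R,4R)-2-[(2R,3S)-3-formyl-3-methyloxiran-2-yl]-4-methyl-5-oxooxolan-3-yl]-3-methylbut-3-en-1-yl (2E)-2-methylbut-2-enoate | O=C[C@@]1(C)O[C@@H]1[C@H]1OC(=O)[C@H](C)[C@@H]1[C@@H](CC(C)=C)OC(=O)/C(C)=C/C | intermediate
27 | diisopinocampheylborinic ester of 28 (isopinocampheyl groups from (+)-α-pinene) | C=CC[C@H](OB([C@@H]2C[C@@H]3C[C@H]([C@H]2C)C3(C)C)[C@@H]2C[C@@H]3C[C@H]([C@H]2C)C3(C)C)[C@@]1(C)O[C@@H]1[C@H]1OC(=O)[C@H](C)[C@@H]1[C@@H](CC(C)=C)OC(=O)/C(C)=C/C | intermediate
28 | (1R)-1-[(2S,3R,4R)-2-[(2R,3R)-3-[(1S)-1-hydroxybut-3-en-1-yl]-3-methyloxiran-2-yl]-4-methyl-5-oxooxolan-3-yl]-3-methylbut-3-en-1-yl (2E)-2-methylbut-2-enoate | C=CC[C@H](O)[C@@]1(C)O[C@@H]1[C@H]1OC(=O)[C@H](C)[C@@H]1[C@@H](CC(C)=C)OC(=O)/C(C)=C/C | intermediate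
29 | (3S,4R,5R,6S,7R,8R,11R)-4,5-epoxy-3-hydroxy-8-[(2E)-2-methylbut-2-enoyloxy]germacr-1(10)Z-en-12,6-olide | C/C=C(\C)C(=O)O[C@@H]1C/C(C)=C\C[C@H](O)[C@@]2(C)O[C@@H]2[C@H]2OC(=O)[C@H](C)[C@@H]21 | target

**Step count and risks**

Total step count: 16. Longest linear sequence: 16 steps (from 1 and 2 to 29).

Steps most likely to fail:

1. Step 16 (ring-closing metathesis). Intermolecular metathesis and catalyst decay may outrun closure of a strained ten-membered ring that must form a trisubstituted olefin while already holding the trans-oxirane and the trans-lactone, and the olefin geometry may not be uniform. The fallback closes the ring before the oxirane is made and lets the ring set the oxirane configuration. It sets out from 24: MnO2 in CH2Cl2 should give the C3 enal F1; Brown allylboration with the (−)-B-allyldiisopinocampheylborane of step 15 should give the (3S)-dienol F2; ring-closing metathesis (second-generation Hoveyda–Grubbs catalyst, toluene, high dilution), now with a flat (E)-olefin in place of the oxirane, should give the macrocyclic dienol F3; hydroxyl-directed epoxidation (VO(acac)2, t-BuOOH) on the open outer face of the ring-bound (E)-olefin should then come back to the route at 29.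

2. Step 7 (key step). Palladium-induced isomerisation of the vinyl oxirane by β-hydride loss may compete, or equilibration may stay incomplete and leave C6 epimers or (Z)-olefin. The fallback makes the same O–C6 bond by electrophile-induced lactonisation and moves the oxygen to C3 by a sigmatropic shift. It sets out from 14: Wittig methylenation (Ph3P=CH2, THF) should give the diene ester F4 and LiOH the dienoic acid F5; phenylselenolactonisation (N-(phenylseleno)phthalimide, CH2Cl2) should add selenium and carboxylate anti across C5=C6 to give the allylic selenide lactone F6; oxidation in the same flask (H2O2, pyridine, 0 °C) should trigger the [2,3]-sigmatropic shift of the selenoxide, which places oxygen on C3 and the (E)-olefin at C4=C5, and comes back at 17.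

3. Step 15 (allylboration of the epoxy aldehyde). Facial selectivity may be poor if reagent and substrate preferences are mismatched at the hindered α-quaternary aldehyde, and the Lewis-acidic borane may open the oxirane. The fallback sets C3 by ketone reduction instead of allyl transfer. It sets out from 26: Barbier allylation (allyl bromide, indium, THF/H2O) without stereocontrol should give the epimeric carbinols F7; Dess–Martin oxidation should give the epoxy ketone F8; Corey–Bakshi–Shibata reduction ((R)-2-methyl-CBS-oxazaborolidine, catecholborane, −78 °C, hydrolytic work-up), with the quaternary oxirane carbon as the large group, should set (3S) and come back at 28.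

**Further compounds**

F1 | step 16 | (1R)-1-[(2R,3R,4R)-4-methyl-2-[(1E)-2-methyl-3-oxoprop-1-en-1-yl]-5-oxooxolan-3-yl]-3-methylbut-3-en-1-yl (2E)-2-methylbut-2-enoate | O=C/C(C)=C/[C@H]1OC(=O)[C@H](C)[C@@H]1[C@@H](CC(C)=C)OC(=O)/C(C)=C/C
F2 | step 16 | (1R)-1-[(2R,3R,4R)-2-[(1E,3S)-3-hydroxy-2-methylhexa-1,5-dien-1-yl]-4-methyl-5-oxooxolan-3-yl]-3-methylbut-3-en-1-yl (2E)-2-methylbut-2-enoate | C=CC[C@H](O)/C(C)=C/[C@H]1OC(=O)[C@H](C)[C@@H]1[C@@H](CC(C)=C)OC(=O)/C(C)=C/C
F3 | step 16 | (3S,6R,7R,8R,11R)-3-hydroxy-8-[(2E)-2-methylbut-2-enoyloxy]germacra-1(10)Z,4E-dien-12,6-olide | C/C=C(\C)C(=O)O[C@@H]1C/C(C)=C\C[C@H](O)/C(C)=C/[C@H]2OC(=O)[C@H](C)[C@@H]21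
F4 | step 7 | methyl (2R,3R,4E)-3-(dimethoxymethyl)-2,6-dimethylhepta-4,6-dienoate | COC(=O)[C@H](C)[C@@H](/C=C/C(C)=C)C(OC)OC
F5 | step 7 | (2R,3R,4E)-3-(dimethoxymethyl)-2,6-dimethylhepta-4,6-dienoic acid | OC(=O)[C@H](C)[C@@H](/C=C/C(C)=C)C(OC)OC
F6 | step 7 | (3R,4S,5S)-4-(dimethoxymethyl)-3-methyl-5-[(1R)-2-methyl-1-(phenylselanyl)prop-2-en-1-yl]oxolan-2-one | C=C(C)[C@@H]([Se]c1ccccc1)[C@H]1OC(=O)[C@H](C)[C@@H]1C(OC)OC
F7 | step 15 | (1R)-1-[(2S,3R,4R)-2-[(2R,3R)-3-(1-hydroxybut-3-en-1-yl)-3-methyloxiran-2-yl]-4-methyl-5-oxooxolan-3-yl]-3-methylbut-3-en-1-yl (2E)-2-methylbut-2-enoate (both carbinol epimers) | C=CCC(O)[C@@]1(C)O[C@@H]1[C@H]1OC(=O)[C@H](C)[C@@H]1[C@@H](CC(C)=C)OC(=O)/C(C)=C/C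
F8 | step 15 | (1R)-1-[(2S,3R,4R)-2-[(2R,3S)-3-(but-3-enoyl)-3-methyloxiran-2-yl]-4-methyl-5-oxooxolan-3-yl]-3-methylbut-3-en-1-yl (2E)-2-methylbut-2-enoate | C=CCC(=O)[C@@]1(C)O[C@@H]1[C@H]1OC(=O)[C@H](C)[C@@H]1[C@@H](CC(C)=C)OC(=O)/C(C)=C/C
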